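**Retrosynthetic overview**

1. Spiro cyclohexane (last ring): the C6–T8 bond and the T7–OH are made together by an aerobic, manganese-mediated oxidative radical 6-endo closure of the trione enol carbon onto an isopropenyl group. This is the one-electron form of the presumed biosynthetic closure and sets C6 and T7. (T1–T8 = terpenoid carbons in geranyl order; C1–C6 = trione ring carbons.)
2. Its precursor, the 6-(cyclopentylmethyl)-4,4-diprenyl trione ⇐ alkylative dearomatisation (double prenylation) ⇐ reductive C-alkylation of 2,4,6-trihydroxyacetophenone with a cyclopentane β-hydroxy aldehyde.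
3. Cyclopentane (first ring; T2, T3, T6): proline 5-enolexo aldol of (3R)-6-oxo-3-isopropenylheptanal ⇐ oxidative cleavage of (R)-limonene 1,2-oxide. T6 comes from the chiral pool; the ring is taken from limonene because closing T2–T6 on an open geranyl chain gives no reliable T3/T6 control in the flask.
4. Ring order: cyclopentane → dearomatised trione ring → spiro cyclohexane; 5 steps.

Assumption: the presumed biogenesis is a 6-geranyl-4,4-diprenyl acetylphloroglucinol whose oxidised geranyl chain first closes T2–T6 to a 3-hydroxy cyclopentane bearing an isopropenyl group (T7=T8), after which C6 closes onto T8 with oxygenation at T7 (via the 7,8-epoxide or its one-electron equivalent); C2 carries the acetyl group, C4 the two prenyl groups, C6 is the spiro carbon.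

**Step 1**
Reactants: 1 (4R)-limonene 1,2-oxide (commercial cis/trans mixture)
Product: 3 (3R)-6-oxo-3-(prop-1-en-2-yl)heptanal, via limonene-1,2-diol 2 (not isolated)
Conditions: HIO4·2H2O (1.1 equiv), THF/H2O 2:1, 0 °C → rt
Reagents that add atoms: water, O
Why: acid-catalysed epoxide hydrolysis followed by Malaprade glycol cleavage opens both epoxide diastereomers to the same keto aldehyde and leaves the C4 stereocentre (future T6) and the isopropenyl group untouched.

**Step 2**
Reactants: 3 (3R)-6-oxo-3-(prop-1-en-2-yl)heptanal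
Product: 4 (1S,2R,5R)-2-hydroxy-2-methyl-5-(prop-1-en-2-yl)cyclopentane-1-carbaldehyde
Conditions: L-proline (20 mol %), DMSO, rt
Reagents that add atoms: none
Why: enamine-mediated 5-enolexo intramolecular aldol addition (List-type aldolisation) of the aldehyde onto the methyl ketone, in which the epimerisable formyl carbon T2 settles trans to the T6 isopropenyl group and the new tertiary OH at T3 forms cis to the formyl group (hydrogen-bonded, cis-selective enolexo transition state), dehydration being slow under proline at rt.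

**Step 3**
Reactants: 4 (1S,2R,5R)-2-hydroxy-2-methyl-5-(prop-1-en-2-yl)cyclopentane-1-carbaldehyde; 5 2,4,6-trihydroxyacetophenone
Product: 7 1-[2,4,6-trihydroxy-3-{[(1S,2R,5R)-2-hydroxy-2-methyl-5-(prop-1-en-2-yl)cyclopentyl]methyl}phenyl]ethan-1-one, via ortho-quinone methide 6 (not isolated)
Conditions: 5 (3 equiv), Hantzsch ester (1.2 equiv), L-proline (20 mol %), EtOH, rt
Reagents that add atoms: none
Why: three-component reductive alkylation (Knoevenagel-type condensation at a free ring carbon to the ortho-quinone methide, then conjugate hydride transfer from the Hantzsch ester) makes the C6–T1 bond without a new stereocentre, excess 5 suppressing double alkylation.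

**Step 4**
Reactants: 7 1-[2,4,6-trihydroxy-3-{[(1S,2R,5R)-2-hydroxy-2-methyl-5-(prop-1-en-2-yl)cyclopentyl]methyl}phenyl]ethan-1-one; 8 prenyl bromide
Product: 10 2-acetyl-3,5-dihydroxy-6-{[(1S,2R,5R)-2-hydroxy-2-methyl-5-(prop-1-en-2-yl)cyclopentyl]methyl}-4,4-bis(3-methylbut-2-en-1-yl)cyclohexa-2,5-dien-1-one, via monoprenyl phenol 9 (not isolated)
Conditions: 8 (2.2 equiv), NaOMe (3 equiv), MeOH, −10 °C → rt
Reagents that add atoms: none
Why: base-mediated C-prenylation of the phloroglucinol anion, first at the free ring CH and then again at that prenyl-bearing carbon (alkylative dearomatisation as in lupulone synthesis), because the carbon carrying the β-branched cyclopentylmethyl group is the more hindered; no stereocentre is formed.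

**Step 5**
Reactants: 10 2-acetyl-3,5-dihydroxy-6-{[(1S,2R,5R)-2-hydroxy-2-methyl-5-(prop-1-en-2-yl)cyclopentyl]methyl}-4,4-bis(3-methylbut-2-en-1-yl)cyclohexa-2,5-dien-1-one
Product: 12 (3'R,3a'S,5'S,7'R,7a'R)-3-acetyl-3',4,7'-trihydroxy-3',7'-dimethyl-5,5-bis(3-methylbut-2-en-1-yl)octahydrospiro[cyclohexane-1,5'-inden]-3-ene-2,6-dione (target CNP0266834.1), via tertiary hydroperoxide 11 (not isolated)
Conditions: Mn(OAc)3·2H2O (20 mol %), air (1 atm), AcOH, rt; then PPh3 (1.5 equiv), 0 °C
Reagents that add atoms: dioxygen, O=O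
Why: Snider-type manganese-mediated oxidative radical cyclisation in its aerobic (Nishino) form, in which the C6 radical of the manganese enolate closes 6-endo-trig on the CH2 terminus of the isopropenyl group through a chair that completes the trans-hydrindane with the gem-diprenyl flank (C5/C4) equatorial and the flat chelated C1 flank axial (sets C6), the tertiary T7 radical then takes up O2 from the equatorial face anti to the axial C1 carbonyl (sets T7, OH equatorial), and PPh3 reduces the hydroperoxide to the alcohol.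

**Compound list**

1 | (4R)-limonene 1,2-oxide, cis/trans mixture | CC1(O2)C2C[C@@H](CC1)C(C)=C | starting material
2 | (4R)-1-methyl-4-(prop-1-en-2-yl)cyclohexane-1,2-diol (not isolated) | CC1(O)C(O)C[C@@H](CC1)C(C)=C | intermediate
3 | (3R)-6-oxo-3-(prop-1-en-2-yl)heptanal | O=CC[C@@H](CCC(C)=O)C(C)=C | intermediate
4 | (1S,2R,5R)-2-hydroxy-2-methyl-5-(prop-1-en-2-yl)cyclopentane-1-carbaldehyde | O=C[C@H]1[C@@H](CC[C@@]1(C)O)C(C)=C | intermediate
5 | 2,4,6-trihydroxyacetophenone | CC(=O)c1c(O)cc(O)cc1O | starting material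
6 | ortho-quinone methide from 4 and 5 (not isolated) | CC(=O)C1=C(O)C=C(O)C(=C[C@H]2[C@@H](CC[C@@]2(C)O)C(C)=C)C1=O | intermediate
7 | 1-[2,4,6-trihydroxy-3-{[(1S,2R,5R)-2-hydroxy-2-methyl-5-(prop-1-en-2-yl)cyclopentyl]methyl}phenyl]ethan-1-one | CC(=O)c1c(O)cc(O)c(C[C@H]2[C@@H](CC[C@@]2(C)O)C(C)=C)c1O | intermediate
8 | prenyl bromide (1-bromo-3-methylbut-2-ene) | CC(C)=CCBr | starting material
9 | 5-prenyl derivative of 7 (not isolated) | CC(=O)c1c(O)c(CC=C(C)C)c(O)c(C[C@H]2[C@@H](CC[C@@]2(C)O)C(C)=C)c1O | intermediate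
10 | 2-acetyl-3,5-dihydroxy-6-{[(1S,2R,5R)-2-hydroxy-2-methyl-5-(prop-1-en-2-yl)cyclopentyl]methyl}-4,4-bis(3-methylbut-2-en-1-yl)cyclohexa-2,5-dien-1-one | CC(=O)C1=C(O)C(CC=C(C)C)(CC=C(C)C)C(O)=C(C[C@H]2[C@@H](CC[C@@]2(C)O)C(C)=C)C1=O | intermediate
11 | T7 hydroperoxide of the target (not isolated) | CC(=O)C1=C(O)C(CC=C(C)C)(CC=C(C)C)C(=O)[C@@]2(C[C@H]3[C@@H](CC[C@@]3(C)O)[C@](C)(OO)C2)C1=O | intermediate
12 | (3'R,3a'S,5'S,7'R,7a'R)-3-acetyl-3',4,7'-trihydroxy-3',7'-dimethyl-5,5-bis(3-methylbut-2-en-1-yl)octahydrospiro[cyclohexane-1,5'-inden]-3-ene-2,6-dione (CNP0266834.1) | CC(=O)C1=C(O)C(CC=C(C)C)(CC=C(C)C)C(=O)[C@@]2(C[C@H]3[C@@H](CC[C@@]3(C)O)[C@](C)(O)C2)C1=O | target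

**Total steps:** 5. **Longest linear sequence:** 5 (1 → 3 → 4 → 7 → 10 → 12).

**Steps most likely to fail (in route order; step 5 is the least certain)**

Step 2 (aldol may dehydrate to the enal or give the wrong T3 epimer). The fallback sets out from 3 and comes back at 4. Compound 3 is closed under dehydrating conditions (piperidine, AcOH, benzene, 80 °C) to the enal (5S)-2-methyl-5-(prop-1-en-2-yl)cyclopent-1-ene-1-carbaldehyde F1. Nucleophilic epoxidation (H2O2, NaOH, MeOH, 0 °C) from the face anti to the isopropenyl group gives the epoxy aldehyde (1S,2S,5R)-5-methyl-2-(prop-1-en-2-yl)-6-oxabicyclo[3.1.0]hexane-1-carbaldehyde F2. Reductive cleavage of the C–O bond alpha to the formyl group ((PhSe)2, NaBH4, AcOH, EtOH, 0 °C), followed by equilibration of the formyl group to the trans position, gives 4. T3 is then fixed by the face of epoxidation and not by the aldol transition state.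

Step 4 (the second prenyl group may enter at the terpenoid-bearing carbon, or O-alkylation may compete). The fallback sets out from 5 and 8 and comes back at 10; the ring is dearomatised before the terpenoid is attached. Compound 5 with 8 (2.2 equiv) and NaOMe in MeOH at 0 °C gives, via the monoprenyl phenol 2,4,6-trihydroxy-3-(3-methylbut-2-en-1-yl)acetophenone F3, the gem-diprenyl trione 2-acetyl-3,5-dihydroxy-4,4-bis(3-methylbut-2-en-1-yl)cyclohexa-2,5-dien-1-one F4. F4 is expected to be the minor product beside the 3,5-diprenyl isomer and is separated by chromatography, which is acceptable on this cheap material. F4, 4 and Hantzsch ester with L-proline (EtOH, rt) then give 10 through the alkylidene trione F5 (Knoevenagel condensation, then conjugate hydride transfer).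

Step 5 (the C6 radical may instead close 5-exo on a C4 prenyl group to a bicyclo[3.2.1]octane, O2 may enter axially at T7, or the C6 epimer may form; a C6 epimer would be separable). The fallback sets out from 4, uses F4 from the fallback to step 4, and comes back at 12; the spiro ring is closed by the two-electron version, with the epoxide installed before any prenyl group is present. Compound 4 is epoxidised at the isopropenyl group (dimethyldioxirane, acetone, −20 °C) to the epoxy aldehyde (1S,2R,5R)-2-hydroxy-2-methyl-5-[(2S)-2-methyloxiran-2-yl]cyclopentane-1-carbaldehyde F6; both T7 epimers form and the (2S)-oxirane is the productive one. F6 and F4 are joined with Hantzsch ester and L-proline, via the alkylidene trione F7, to the epoxy trione 2-acetyl-3,5-dihydroxy-6-({(1S,2R,5R)-2-hydroxy-2-methyl-5-[(2S)-2-methyloxiran-2-yl]cyclopentyl}methyl)-4,4-bis(3-methylbut-2-en-1-yl)cyclohexa-2,5-dien-1-one F8. Cs2CO3 in DMF at 40 °C then closes the ring by 6-exo-tet opening of the epoxide at T8 by C6, giving 12 directly. Only the (2S)-oxirane can reach the chair transition state with the oxygen anti to the incoming carbon on the trans-fused bicycle, so the closure itself selects T7 and the other epimer is left behind and removed.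

**Further compounds**

F1 | step 2 | (5S)-2-methyl-5-(prop-1-en-2-yl)cyclopent-1-ene-1-carbaldehyde | O=CC1=C(C)CC[C@H]1C(C)=C
F2 | step 2 | (1S,2S,5R)-5-methyl-2-(prop-1-en-2-yl)-6-oxabicyclo[3.1.0]hexane-1-carbaldehyde | O=C[C@]1(O2)[C@H](C(C)=C)CC[C@]12C
F3 | step 4 | 2,4,6-trihydroxy-3-(3-methylbut-2-en-1-yl)acetophenone | CC(=O)c1c(O)cc(O)c(CC=C(C)C)c1O
F4 | step 4 | 2-acetyl-3,5-dihydroxy-4,4-bis(3-methylbut-2-en-1-yl)cyclohexa-2,5-dien-1-one | CC(=O)C1=C(O)C(CC=C(C)C)(CC=C(C)C)C(O)=CC1=O
F5 | step 4 | alkylidene trione from F4 and 4 | CC(=O)C1=C(O)C(CC=C(C)C)(CC=C(C)C)C(=O)C(=C[C@H]2[C@@H](CC[C@@]2(C)O)C(C)=C)C1=O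
F6 | step 5 | (1S,2R,5R)-2-hydroxy-2-methyl-5-[(2S)-2-methyloxiran-2-yl]cyclopentane-1-carbaldehyde | O=C[C@H]1[C@@H](CC[C@@]1(C)O)[C@]2(C)OC2
F7 | step 5 | alkylidene trione from F4 and F6 | CC(=O)C1=C(O)C(CC=C(C)C)(CC=C(C)C)C(=O)C(=C[C@H]2[C@@H](CC[C@@]2(C)O)[C@]3(C)OC3)C1=O
F8 | step 5 | 2-acetyl-3,5-dihydroxy-6-({(1S,2R,5R)-2-hydroxy-2-methyl-5-[(2S)-2-methyloxiran-2-yl]cyclopentyl}methyl)-4,4-bis(3-methylbut-2-en-1-yl)cyclohexa-2,5-dien-1-one | CC(=O)C1=C(O)C(CC=C(C)C)(CC=C(C)C)C(O)=C(C[C@H]2[C@@H](CC[C@@]2(C)O)[C@]3(C)OC3)C1=O
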